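**Retrosynthetic overview**
1. Aspidin PB ⇐ MOM cleavage ⇐ C‑propanoylation of the one free CH of the six‑membered ring (O‑to‑C acyl shift) ⇐ hydrolysis of two ethyl enol ethers ⇐ dienone 22.
2. 22 ⇐ annulation of 3‑ethoxy‑4,4‑dimethylcyclobutenone 18 with the aryl‑substituted ynol ether 15: the two alkyne carbons are inserted into the C(=O)–CH= bond of 18, which builds the non‑aromatic six‑membered ring and joins the two halves of the target in one operation.
3. Enabling feature: the quaternary C(CH3)2 carbon of the non‑aromatic six‑membered ring, bonded to two oxygen‑bearing ring carbons of a 1,3,5‑trioxygenated ring. As C4 of a cyclobutenone it sits next to the ketene‑forming carbonyl, and after 6π closure it blocks aromatisation, so the ring stops at the cyclohexadienone (filicinic acid) level.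
4. 15 ⇐ Stille coupling of benzylic chloride 11 with stannylated ethoxyethyne 14; 11 ⇐ three successive directed ortho‑metalations of bis‑MOM 5‑methoxyresorcinol (CH2OH, CH3, butanoyl).
5. Ring order: the benzene ring is bought; the cyclobutenone ring comes from dimethylketene and ethoxyethyne by [2+2]; the six‑membered dienone ring is formed last, in the key step.

Key step: step 9

Remark: enolised β‑di‑ and β‑triketones (23, 25, 26, 27) are written as one tautomer each, 27 in the tautomer of the target formula. The target has no stereocentre; 20 is racemic and transient.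

Step 1
Reactants: 1 5-methoxybenzene-1,3-diol
Product: 2 1-methoxy-3,5-bis(methoxymethoxy)benzene
Conditions: MOMCl (2.5 equiv), i-Pr2NEt, CH2Cl2, 0 °C to rt
Reagents that add atoms: chloromethyl methyl ether, COCCl
Why: Williamson-type O-alkylation of both phenols (MOM protection), which also installs the directing groups for the three metalations that follow.

Step 2
Reactants: 2 1-methoxy-3,5-bis(methoxymethoxy)benzene
Product: 4 [4-methoxy-2,6-bis(methoxymethoxy)phenyl]methanol, via aryllithium 3 (not isolated)
Conditions: n-BuLi (1.1 equiv), THF, 0 °C; paraformaldehyde, −78 °C to rt; H2O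
Reagents that add atoms: formaldehyde (from paraformaldehyde), C=O
Why: Directed ortho-metalation should take place at the C–H flanked by the two MOM ethers (double chelation; MOM directs more strongly than OMe), and the aryllithium is hydroxymethylated by formaldehyde.

Step 3
Reactants: 4 [4-methoxy-2,6-bis(methoxymethoxy)phenyl]methanol
Product: 6 [4-methoxy-3-methyl-2,6-bis(methoxymethoxy)phenyl]methanol, via dilithio species 5 (not isolated)
Conditions: n-BuLi (2.2 equiv), TMEDA, THF, −20 to 0 °C; MeI (1.0 equiv), −78 °C; H2O
Reagents that add atoms: iodomethane, CI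
Why: Directed ortho-metalation of the lithium alkoxide at one of the two symmetry-equivalent C–H positions between OMOM and OMe, then C-methylation, which at −78 °C should be much faster than O-methylation of the lithium alkoxide.

Step 4
Reactants: 6 [4-methoxy-3-methyl-2,6-bis(methoxymethoxy)phenyl]methanol; 7 N-methoxy-N-methylbutanamide
Product: 9 1-[3-(hydroxymethyl)-6-methoxy-5-methyl-2,4-bis(methoxymethoxy)phenyl]butan-1-one, via dilithio species 8 (not isolated)
Conditions: n-BuLi (2.2 equiv), TMEDA, THF, −20 to 0 °C; 7, −78 to 0 °C; H2O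
Reagents that add atoms: none
Why: Directed ortho-metalation at the only ring C–H left (between OMOM and OMe, preferred over lateral lithiation of the methyl group), then Weinreb ketone synthesis, which stops at the ketone.

Step 5
Reactants: 9 1-[3-(hydroxymethyl)-6-methoxy-5-methyl-2,4-bis(methoxymethoxy)phenyl]butan-1-one
Product: 11 1-[3-(chloromethyl)-6-methoxy-5-methyl-2,4-bis(methoxymethoxy)phenyl]butan-1-one, via benzylic mesylate 10 (not isolated)
Conditions: MsCl, Et3N, LiCl, THF, 0 °C
Reagents that add atoms: lithium chloride, [Li+].[Cl-]; methanesulfonyl chloride, CS(=O)(=O)Cl (its atoms stay only in 10)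
Why: Mesylation and chloride displacement under non-acidic conditions keep the MOM ethers intact, and the hexasubstituted ring cannot alkylate itself, so the activated benzylic chloride should be isolable and is used at once.

Step 6
Reactants: 12 ethoxyethyne
Product: 14 tributyl(ethoxyethynyl)stannane, via lithium acetylide 13 (not isolated)
Conditions: n-BuLi, THF, −78 °C; Bu3SnCl, −78 °C to rt
Reagents that add atoms: tributyltin chloride, CCCC[Sn](Cl)(CCCC)CCCC
Why: Deprotonation of the terminal alkyne and stannylation of the lithium acetylide, a standard route to alkynylstannanes.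

Step 7
Reactants: 11 1-[3-(chloromethyl)-6-methoxy-5-methyl-2,4-bis(methoxymethoxy)phenyl]butan-1-one; 14 tributyl(ethoxyethynyl)stannane
Product: 15 1-[3-(3-ethoxyprop-2-yn-1-yl)-6-methoxy-5-methyl-2,4-bis(methoxymethoxy)phenyl]butan-1-one
Conditions: Pd(PPh3)4 (5 mol%), THF, 50 °C; chromatography on Et3N-deactivated silica
Reagents that add atoms: none
Why: Stille coupling of a benzylic chloride with an alkynylstannane (oxidative addition to zerovalent palladium, selective transfer of the alkynyl group from tin), under neutral conditions that should tolerate the hindered aryl ketone, the MOM ethers and the acid-sensitive ynol ether.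

Step 8
Reactants: 16 2-methylpropanoyl chloride; 12 ethoxyethyne
Product: 18 3-ethoxy-4,4-dimethylcyclobut-2-en-1-one, via dimethylketene 17 (not isolated)
Conditions: Et3N, Et2O, 0 °C to rt
Reagents that add atoms: none
Why: Dehydrochlorination gives dimethylketene, which adds to the ynol ether in a thermal [2+2] cycloaddition with the ketene carbonyl carbon bonding to the unsubstituted, nucleophilic alkyne carbon, the usual route to 3-alkoxycyclobutenones.

Step 9
Reactants: 18 3-ethoxy-4,4-dimethylcyclobut-2-en-1-one; 15 1-[3-(3-ethoxyprop-2-yn-1-yl)-6-methoxy-5-methyl-2,4-bis(methoxymethoxy)phenyl]butan-1-one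
Product: 22 1-[3-[(2,4-diethoxy-5,5-dimethyl-6-oxocyclohexa-1,3-dien-1-yl)methyl]-6-methoxy-5-methyl-2,4-bis(methoxymethoxy)phenyl]butan-1-one, via vinylketene 19 (not isolated), via cyclobutenone adduct 20 (not isolated), via dienylketene 21 (not isolated)
Conditions: PhMe, 90–100 °C, sealed tube, 18 in slight excess
Reagents that add atoms: none
Why: Proposed new method: heating opens the strained cyclobutenone 18 by 4π-electrocyclic ring opening to vinylketene 19, whose ketene C=C adds the ynol ether of 15 in a [2+2] cycloaddition to give 20, and a second 4π opening to dienylketene 21 followed by 6π-electrocyclisation should deliver 22, so that in the net change the two alkyne carbons are inserted into the C1–C2 bond of 18. The closest known reaction type is the Danheiser benzannulation of cyclobutenones with alkoxy- or siloxyalkynes, and the last event is the known thermal reclosure of the dienylketenes that form on irradiation of 6,6-disubstituted cyclohexa-2,4-dienones; new is the combination on a 4,4-dimethylcyclobutenone, where the closing terminus is quaternary and the product must remain a dienone instead of becoming a phenol. Mode of closure: the four-membered ring of 20 forms by ketene–alkyne [2+2] cycloaddition and the six-membered ring of 22 by thermal disrotatory 6π-electrocyclisation of an all-carbon triene, with the new C–C bond between the ketene carbon and the CMe2 terminus. No stereocentre is formed in 22; the single stereocentre of 20 is racemic and is erased on ring opening, and only the isomer of 21 with the ketene and the C(OEt)=CMe2 group cis on the central double bond can close, the other one reverting to 20. The selectivity needed is the regiochemistry of the [2+2] step, secured by the polarisation of the ynol ether (its nucleophilic carbon, the one carrying the arylmethyl group, bonds to the electrophilic ketene carbon), and [2+2] instead of [4+2] addition to 19, secured by the fully substituted diene terminus. The hindered aryl ketone, the MOM ethers and the methyl ether have no pathway with a non-activated ketene under neutral thermal conditions, and the temperature is kept below the onset of retro-ene loss of ethene from the ethyl ynol ether.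

Step 10
Reactants: 22 1-[3-[(2,4-diethoxy-5,5-dimethyl-6-oxocyclohexa-1,3-dien-1-yl)methyl]-6-methoxy-5-methyl-2,4-bis(methoxymethoxy)phenyl]butan-1-one
Product: 23 1-[3-[(2-hydroxy-3,3-dimethyl-4,6-dioxocyclohex-1-en-1-yl)methyl]-6-methoxy-5-methyl-2,4-bis(methoxymethoxy)phenyl]butan-1-one
Conditions: 0.5 M aq. HCl, THF, rt
Reagents that add atoms: water, O
Why: Acid-catalysed hydrolysis of the enol ether and of the vinylogous ester that remains (C-protonation, hydration, loss of ethanol) should be far faster than cleavage of aryl MOM ethers in dilute aqueous acid at room temperature.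

Step 11
Reactants: 23 1-[3-[(2-hydroxy-3,3-dimethyl-4,6-dioxocyclohex-1-en-1-yl)methyl]-6-methoxy-5-methyl-2,4-bis(methoxymethoxy)phenyl]butan-1-one; 24 propanoyl chloride
Product: 26 1-[3-[(2,6-dihydroxy-3,3-dimethyl-4-oxo-5-propanoylcyclohexa-1,5-dien-1-yl)methyl]-6-methoxy-5-methyl-2,4-bis(methoxymethoxy)phenyl]butan-1-one, via enol propanoate 25 (not isolated)
Conditions: EtCOCl (1.1 equiv), Et3N, CH2Cl2, 0 °C; then DMAP (cat.), rt
Reagents that add atoms: none
Why: O-acylation of the enolised trione followed by the DMAP-catalysed enol ester to triketone rearrangement (a Fries-type O-to-C 1,3-acyl shift) should place the propanoyl group on the only unsubstituted ring carbon between two carbonyl groups, where the product is held as a stabilised enolised β-triketone, while the MOM-masked phenols cannot be acylated.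

Step 12
Reactants: 26 1-[3-[(2,6-dihydroxy-3,3-dimethyl-4-oxo-5-propanoylcyclohexa-1,5-dien-1-yl)methyl]-6-methoxy-5-methyl-2,4-bis(methoxymethoxy)phenyl]butan-1-one
Product: 27 Aspidin PB
Conditions: conc. HCl (cat.), MeOH, 40 °C
Reagents that add atoms: none
Why: Acid-catalysed transacetalisation to methanol removes both MOM groups under conditions mild enough to avoid cyclodehydration between a freed phenol and the neighbouring enol.

**Compound list**
1 | 5-methoxybenzene-1,3-diol (5-methoxyresorcinol) | COc1cc(O)cc(O)c1 | starting material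
2 | 1-methoxy-3,5-bis(methoxymethoxy)benzene | COCOc1cc(OC)cc(OCOC)c1 | intermediate
3 | [4-methoxy-2,6-bis(methoxymethoxy)phenyl]lithium (not isolated) | [Li]c1c(OCOC)cc(OC)cc1OCOC | intermediate
4 | [4-methoxy-2,6-bis(methoxymethoxy)phenyl]methanol | OCc1c(OCOC)cc(OC)cc1OCOC | intermediate
5 | lithium [3-lithio-4-methoxy-2,6-bis(methoxymethoxy)phenyl]methanolate (not isolated) | [Li]OCc1c(OCOC)c([Li])c(OC)cc1OCOC | intermediate
6 | [4-methoxy-3-methyl-2,6-bis(methoxymethoxy)phenyl]methanol | OCc1c(OCOC)c(C)c(OC)cc1OCOC | intermediate
7 | N-methoxy-N-methylbutanamide | CCCC(=O)N(C)OC | starting material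
8 | lithium [5-lithio-4-methoxy-3-methyl-2,6-bis(methoxymethoxy)phenyl]methanolate (not isolated) | [Li]OCc1c(OCOC)c(C)c(OC)c([Li])c1OCOC | intermediate
9 | 1-[3-(hydroxymethyl)-6-methoxy-5-methyl-2,4-bis(methoxymethoxy)phenyl]butan-1-one | CCCC(=O)c1c(OCOC)c(CO)c(OCOC)c(C)c1OC | intermediate
10 | [3-butanoyl-4-methoxy-5-methyl-2,6-bis(methoxymethoxy)phenyl]methyl methanesulfonate (not isolated) | CCCC(=O)c1c(OCOC)c(COS(C)(=O)=O)c(OCOC)c(C)c1OC | intermediate
11 | 1-[3-(chloromethyl)-6-methoxy-5-methyl-2,4-bis(methoxymethoxy)phenyl]butan-1-one | CCCC(=O)c1c(OCOC)c(CCl)c(OCOC)c(C)c1OC | intermediate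
12 | ethoxyethyne (ethoxyacetylene) | CCOC#C | starting material
13 | (ethoxyethynyl)lithium (not isolated) | CCOC#C[Li] | intermediate
14 | tributyl(ethoxyethynyl)stannane | CCCC[Sn](CCCC)(CCCC)C#COCC | intermediate
15 | 1-[3-(3-ethoxyprop-2-yn-1-yl)-6-methoxy-5-methyl-2,4-bis(methoxymethoxy)phenyl]butan-1-one | CCCC(=O)c1c(OCOC)c(CC#COCC)c(OCOC)c(C)c1OC | intermediate
16 | 2-methylpropanoyl chloride (isobutyryl chloride) | CC(C)C(Cl)=O | starting material
17 | dimethylketene (not isolated) | CC(C)=C=O | intermediate
18 | 3-ethoxy-4,4-dimethylcyclobut-2-en-1-one | CCOC1=CC(=O)C1(C)C | intermediate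
19 | 3-ethoxy-4-methylpenta-1,3-dien-1-one, vinylketene (not isolated) | CCOC(C=C=O)=C(C)C | intermediate
20 | racemic 1-[3-[[2-ethoxy-3-(1-ethoxy-2-methylprop-1-en-1-yl)-4-oxocyclobut-1-en-1-yl]methyl]-6-methoxy-5-methyl-2,4-bis(methoxymethoxy)phenyl]butan-1-one (not isolated) | CCCC(=O)c1c(OCOC)c(CC2=C(OCC)C(C(OCC)=C(C)C)C2=O)c(OCOC)c(C)c1OC | intermediate
21 | (3E)-2-[[3-butanoyl-4-methoxy-5-methyl-2,6-bis(methoxymethoxy)phenyl]methyl]-3,5-diethoxy-6-methylhepta-1,3,5-trien-1-one, dienylketene with the ketene and the C(OEt)=CMe2 group cis on the central double bond (not isolated) | CCCC(=O)c1c(OCOC)c(CC(=C=O)/C(OCC)=C\C(OCC)=C(C)C)c(OCOC)c(C)c1OC | intermediate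
22 | 1-[3-[(2,4-diethoxy-5,5-dimethyl-6-oxocyclohexa-1,3-dien-1-yl)methyl]-6-methoxy-5-methyl-2,4-bis(methoxymethoxy)phenyl]butan-1-one | CCCC(=O)c1c(OCOC)c(CC2=C(OCC)C=C(OCC)C(C)(C)C2=O)c(OCOC)c(C)c1OC | intermediate
23 | 1-[3-[(2-hydroxy-3,3-dimethyl-4,6-dioxocyclohex-1-en-1-yl)methyl]-6-methoxy-5-methyl-2,4-bis(methoxymethoxy)phenyl]butan-1-one (one enol tautomer of the trione) | CCCC(=O)c1c(OCOC)c(CC2=C(O)C(C)(C)C(=O)CC2=O)c(OCOC)c(C)c1OC | intermediate
24 | propanoyl chloride | CCC(=O)Cl | starting material
25 | 6-[[3-butanoyl-4-methoxy-5-methyl-2,6-bis(methoxymethoxy)phenyl]methyl]-5-hydroxy-4,4-dimethyl-3-oxocyclohexa-1,5-dien-1-yl propanoate (not isolated) | CCCC(=O)c1c(OCOC)c(CC2=C(O)C(C)(C)C(=O)C=C2OC(=O)CC)c(OCOC)c(C)c1OC | intermediate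
26 | 1-[3-[(2,6-dihydroxy-3,3-dimethyl-4-oxo-5-propanoylcyclohexa-1,5-dien-1-yl)methyl]-6-methoxy-5-methyl-2,4-bis(methoxymethoxy)phenyl]butan-1-one | CCCC(=O)c1c(OCOC)c(CC2=C(O)C(C)(C)C(=O)C(C(=O)CC)=C2O)c(OCOC)c(C)c1OC | intermediate
27 | Aspidin PB, 1-[3-[(2,6-dihydroxy-3,3-dimethyl-4-oxo-5-propanoylcyclohexa-1,5-dien-1-yl)methyl]-2,4-dihydroxy-6-methoxy-5-methylphenyl]butan-1-one | CCCC(=O)c1c(O)c(CC2=C(O)C(C)(C)C(=O)C(C(=O)CC)=C2O)c(O)c(C)c1OC | target

**Step count and risks**
Total step count: 12. Longest linear sequence: 10 steps (1, 2, 3, 4, 5, 7, 9, 10, 11, 12); steps 6 and 8 are side branches.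

Risk 1, step 9 (Proposed new method). The ring opening of the 4,4-dimethylcyclobutenone needs one methyl group to rotate inward and may be slow. Retro-ene loss of ethene from the ynol ether and oligomerisation of the ketenes could then take over before the annulation is complete. The fallback uses known chemistry only; it sets out from 15 and comes back to the route at 23, replacing steps 8, 9 and 10. Acid-catalysed hydration of the ynol ether (PPTS, wet THF, rt) should give ethyl 3-[3-butanoyl-4-methoxy-5-methyl-2,6-bis(methoxymethoxy)phenyl]propanoate F1. Crossed Claisen condensation of F1 with an excess of the lithium enolate of commercial methyl 2,2-dimethyl-3-oxobutanoate (LiN(i-Pr)2, THF, −78 to 0 °C) should give methyl 7-[3-butanoyl-4-methoxy-5-methyl-2,6-bis(methoxymethoxy)phenyl]-2,2-dimethyl-3,5-dioxoheptanoate F2. Dieckmann-type cyclisation of F2 (NaOMe, MeOH, reflux), in which the terminal carbanion of the diketone attacks the ester, should close the six-membered ring to 23, whose stable enolate is the thermodynamic sink.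

Risk 2, step 7. Ionisation of the electron-rich benzylic chloride, helped by the neighbouring MOM oxygen, may compete with oxidative addition and transmetalation, and the ynol ether may hydrate during isolation. The fallback sets out from 11 and comes back to the route at 23, replacing steps 6 to 10. Alkylation of sodium diethyl malonate (NaH, THF, 0 °C) with 11 should give diethyl 2-[[3-butanoyl-4-methoxy-5-methyl-2,6-bis(methoxymethoxy)phenyl]methyl]propanedioate F3. Krapcho dealkoxycarbonylation (LiCl, wet DMSO, 140 °C) should give the propanoate F1 described above. The Claisen condensation to the dioxoheptanoate F2 and its Dieckmann-type cyclisation then lead to 23 as in the first fallback.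

Risk 3, step 11. The acyl transfer may stop at the O-acyl stage, or acylation at the substituted ring carbon may be followed by retro-Claisen ring cleavage. The fallback changes the order of events: the acyl group is placed before the two halves are joined. It sets out from 11 and comes back to the route at 26, replacing steps 6 to 11. Double C-methylation at one ring carbon of commercial 1-(2,4,6-trihydroxyphenyl)propan-1-one with MeI and NaOMe in MeOH should give 3,5-dihydroxy-6,6-dimethyl-2-propanoylcyclohexa-2,4-dien-1-one F4 (2-propanoylfilicinic acid). C-Benzylation of its sodium salt with chloride 11 (NaOMe, MeOH, 0 °C) at the one remaining ring CH should give 26.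

Further compounds
F1 | step 9 | ethyl 3-[3-butanoyl-4-methoxy-5-methyl-2,6-bis(methoxymethoxy)phenyl]propanoate | CCCC(=O)c1c(OCOC)c(CCC(=O)OCC)c(OCOC)c(C)c1OC
F2 | step 9 | methyl 7-[3-butanoyl-4-methoxy-5-methyl-2,6-bis(methoxymethoxy)phenyl]-2,2-dimethyl-3,5-dioxoheptanoate | CCCC(=O)c1c(OCOC)c(CCC(=O)CC(=O)C(C)(C)C(=O)OC)c(OCOC)c(C)c1OC
F3 | step 7 | diethyl 2-[[3-butanoyl-4-methoxy-5-methyl-2,6-bis(methoxymethoxy)phenyl]methyl]propanedioate | CCCC(=O)c1c(OCOC)c(CC(C(=O)OCC)C(=O)OCC)c(OCOC)c(C)c1OC
F4 | step 11 | 3,5-dihydroxy-6,6-dimethyl-2-propanoylcyclohexa-2,4-dien-1-one (2-propanoylfilicinic acid) | CCC(=O)C1=C(O)C=C(O)C(C)(C)C1=O
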